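**Plan**

1. Target numbering: ring A = O1, C2 (aryl), C3 (CH2OH), C4 (aroyl), C5. The oxygen of the C3 CH2OH and the ketone carbon on C4 are cis and 1,4-related, so they are the two ends of a second tetrahydrofuran (ring B) fused cis at C3–C4. The target is therefore a furofuran opened at one 4-hydroxybenzylic C–O bond.
2. Retrosynthesis: (a) benzyl off the ring A phenol; (b) ketone and CH2OH back to the ring B benzylic ether, giving an unequally protected syringaresinol with a C2-symmetric core; (c) C3–C4 and O1–C2 cut together to an acyclic epoxy cinnamyl ether; (d) its ether C–O cut to an epoxy alcohol and a cinnamyl bromide.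
3. Forward: syringaldehyde gives the silyl-protected epoxy alcohol (3 steps) and sinapyl alcohol the benzyl-protected bromide (2 steps); they are joined by Williamson etherification. One titanocene cascade then closes ring B (C3–C4, radical 5-exo) and ring A (O1–C2, ionic) in that order, followed by desilylation, DDQ opening of ring B and hydrogenolysis.
4. Stereochemistry: a single carbinol centre from a Sharpless kinetic resolution steers C4, C3 and C2 in the cascade and is erased when it becomes the ketone carbon. The cis C3/C4 relation is held by the ring fusion until that last oxidation.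
5. Both benzylic carbons carry 4-oxygenated 3,5-dimethoxyphenyl rings, which allows easy ionisation of a benzylic iodide at C2 and phenol-triggered hydride loss at the ring B benzylic carbon. Because the core is C2-symmetric, the ring that opens is chosen only by which phenol is free.

Key step: step 7

Assumption: in the Sharpless kinetic resolution the aryl group is taken to occupy the place of the carbinol substituent in the usual model, so that D-(−)-diisopropyl tartrate consumes the (S)-alcohol.

**Step 1**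
Reactants: 1 syringaldehyde
Product: 2 3,5-dimethoxy-4-(triisopropylsilyloxy)benzaldehyde
Conditions: TIPSCl (1.2 equiv), imidazole (2.5 equiv), DMF, rt
Reagents that add atoms: triisopropylsilyl chloride, CC(C)[Si](Cl)(C(C)C)C(C)C
Why: Silylation of a phenol, giving an ether that should survive the Grignard, titanium and alkoxide steps and come off with fluoride before the oxidation.

**Step 2**
Reactants: 2 3,5-dimethoxy-4-(triisopropylsilyloxy)benzaldehyde
Product: 3 rac-1-[3,5-dimethoxy-4-(triisopropylsilyloxy)phenyl]prop-2-en-1-ol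
Conditions: vinylmagnesium bromide (1.2 equiv), THF, −78 °C to 0 °C; aq. NH4Cl
Reagents that add atoms: vinylmagnesium bromide, C=C[Mg]Br
Why: Grignard addition to an aryl aldehyde should give the racemic secondary allylic alcohol needed for the resolution.

**Step 3**
Reactants: 3 rac-1-[3,5-dimethoxy-4-(triisopropylsilyloxy)phenyl]prop-2-en-1-ol
Product: 4 (R)-[3,5-dimethoxy-4-(triisopropylsilyloxy)phenyl][(2S)-oxiran-2-yl]methanol
Conditions: Ti(OiPr)4 (0.1 equiv), D-(−)-diisopropyl tartrate (0.15 equiv), tBuOOH (0.45 equiv), 4 Å molecular sieves, CH2Cl2, −20 °C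
Reagents that add atoms: tert-butyl hydroperoxide, CC(C)(C)OO
Why: Sharpless kinetic resolution, in which the (S)-carbinol should be the fast-reacting enantiomer with the D-(−)-tartrate and be epoxidised to the erythro (1R,2S) epoxy alcohol while the (R)-alcohol stays behind, with the limited peroxide holding conversion below half so that the product should derive almost only from the fast enantiomer, and with only the carbinol centre mattering later because the epoxide carbon becomes a planar radical.

**Step 4**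
Reactants: 5 (E)-sinapyl alcohol
Product: 6 (E)-3-[4-(benzyloxy)-3,5-dimethoxyphenyl]prop-2-en-1-ol
Conditions: BnBr (1.1 equiv), K2CO3 (1.5 equiv), acetone, 50 °C
Reagents that add atoms: benzyl bromide, BrCc1ccccc1
Why: Williamson alkylation of the phenoxide, which should be selective because the carbonate deprotonates the phenol and not the allylic alcohol.

**Step 5**
Reactants: 6 (E)-3-[4-(benzyloxy)-3,5-dimethoxyphenyl]prop-2-en-1-ol
Product: 7 2-(benzyloxy)-5-[(E)-3-bromoprop-1-en-1-yl]-1,3-dimethoxybenzene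
Conditions: PBr3 (0.4 equiv), Et2O, 0 °C; used crude at once
Reagents that add atoms: phosphorus tribromide, BrP(Br)Br
Why: Conversion of a primary allylic alcohol to the bromide with PBr3 should give the linear (E)-cinnamyl bromide, the conjugated and thermodynamically preferred isomer.

**Step 6**
Reactants: 4 (R)-[3,5-dimethoxy-4-(triisopropylsilyloxy)phenyl][(2S)-oxiran-2-yl]methanol; 7 2-(benzyloxy)-5-[(E)-3-bromoprop-1-en-1-yl]-1,3-dimethoxybenzene
Product: 8 (2S)-2-[(R)-{[(2E)-3-(4-benzyloxy-3,5-dimethoxyphenyl)prop-2-en-1-yl]oxy}[3,5-dimethoxy-4-(triisopropylsilyloxy)phenyl]methyl]oxirane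
Conditions: NaH (1.1 equiv), Bu4NI (0.1 equiv), THF, 0 °C to rt
Reagents that add atoms: none
Why: Williamson etherification, in which the sodium alkoxide of the epoxy alcohol should displace the primary allylic bromide by SN2 in an aprotic medium at low temperature where Payne rearrangement is slow, without touching either stereocentre.

**Step 7**
Reactants: 8 (2S)-2-[(R)-{[(2E)-3-(4-benzyloxy-3,5-dimethoxyphenyl)prop-2-en-1-yl]oxy}[3,5-dimethoxy-4-(triisopropylsilyloxy)phenyl]methyl]oxirane
Product: 10 (1S,3aR,4S,6aR)-1-[4-(benzyloxy)-3,5-dimethoxyphenyl]-4-[3,5-dimethoxy-4-(triisopropylsilyloxy)phenyl]tetrahydro-1H,3H-furo[3,4-c]furan, via benzylic iodide 9 (not isolated)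
Conditions: Cp2TiCl2 (2.5 equiv), Zn dust, THF, rt (gives green Cp2TiCl), added dropwise to 8 in THF, rt; then I2 (1.2 equiv), THF, 40 °C; aq. Na2S2O3
Reagents that add atoms: none
Why: Cp2TiCl (trivalent titanium) transfers one electron to the epoxide, which opens at the more substituted carbon to a secondary radical at the future C4 with the primary oxygen held as a titanium alkoxide; this radical adds 5-exo-trig to the cinnamyl double bond (closing ring B and forming C3–C4), the benzylic radical at the future C2 is captured by a second Cp2TiCl, and iodine turns the benzylic C–Ti bond into an ionisable benzylic iodide that the titanium alkoxide displaces in a 5-exo-tet closure (forming O1–C2 and ring A). The closest known reaction type is the titanocene-mediated reductive epoxide opening with radical cyclisation (Nugent–RajanBabu) of epoxy allyl ethers followed by iodine-induced etherification, which is established for 2,6-diaryl furofurans. C4 and C3 are set in the radical step under control of the carbinol stereocentre: in the chair-like transition state the aryl group on the ring B benzylic carbon sits pseudo-equatorial, which places it trans to the CH2O–Ti arm on C4 and puts that arm cis to the new benzylic carbon on C3, the only arrangement from which the cis-fused bicycle can close. C2 is set in the ionic closure, where the aryl group takes the exo (convex) position trans to the ring B CH2 on C3, and because the 4-oxygenated benzylic iodide ionises reversibly this centre should settle under thermodynamic control. The step needs the 5-exo cyclisation to outrun reduction of the first radical by a second Cp2TiCl (which would end in deoxygenation) and needs opening at the secondary epoxide carbon; the aryl-activated alkene acceptor, the dropwise addition of the titanium reagent and the greater stability of the secondary radical should secure both.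

**Step 8**
Reactants: 10 (1S,3aR,4S,6aR)-1-[4-(benzyloxy)-3,5-dimethoxyphenyl]-4-[3,5-dimethoxy-4-(triisopropylsilyloxy)phenyl]tetrahydro-1H,3H-furo[3,4-c]furan
Product: 11 4-[(1S,3aR,4S,6aR)-4-[4-(benzyloxy)-3,5-dimethoxyphenyl]tetrahydro-1H,3H-furo[3,4-c]furan-1-yl]-2,6-dimethoxyphenol
Conditions: TBAF (1.1 equiv), AcOH (1.1 equiv), THF, 0 °C
Reagents that add atoms: none
Why: Fluoride cleavage of an aryl silyl ether should free only the ring B phenol, since the benzyl ether and the furofuran are inert to buffered fluoride.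

**Step 9**
Reactants: 11 4-[(1S,3aR,4S,6aR)-4-[4-(benzyloxy)-3,5-dimethoxyphenyl]tetrahydro-1H,3H-furo[3,4-c]furan-1-yl]-2,6-dimethoxyphenol
Product: 14 (2S,3R,4R)-2-[4-(benzyloxy)-3,5-dimethoxyphenyl]-3-(hydroxymethyl)-4-(4-hydroxy-3,5-dimethoxybenzoyl)tetrahydrofuran, via quinone methide 12 (not isolated), via hemiketal 13 (not isolated)
Conditions: DDQ (1.05 equiv), THF/pH 7 phosphate buffer (10:1), 0 °C
Reagents that add atoms: water, O
Why: DDQ oxidation of a 4-hydroxybenzylic ether should remove hydride through the free phenol to give the ring B alkoxy quinone methide, which water attacks at the benzylic carbon to a hemiketal that opens to the aryl ketone and frees the C3 CH2OH, while the benzyl-protected ring lacks the phenol and should react far more slowly and the buffered cold medium should leave the now enolisable C4 centre untouched.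

**Step 10**
Reactants: 14 (2S,3R,4R)-2-[4-(benzyloxy)-3,5-dimethoxyphenyl]-3-(hydroxymethyl)-4-(4-hydroxy-3,5-dimethoxybenzoyl)tetrahydrofuran
Product: 15 ciwujiatone, (2S,3R,4R)-2-(4-hydroxy-3,5-dimethoxyphenyl)-3-(hydroxymethyl)-4-(4-hydroxy-3,5-dimethoxybenzoyl)tetrahydrofuran
Conditions: H2 (1 atm), 10% Pd/C, EtOAc, rt, stopped at full conversion
Reagents that add atoms: none
Why: Hydrogenolysis of an aryl benzyl ether under neutral conditions should be much faster than reduction of the electron-rich aryl ketone or cleavage of the ring A benzylic C–O bond, and involves no base that could epimerise C4.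

**Compound list**

1 | syringaldehyde (4-hydroxy-3,5-dimethoxybenzaldehyde) | COc1cc(C=O)cc(OC)c1O | starting material
2 | 3,5-dimethoxy-4-(triisopropylsilyloxy)benzaldehyde | COc1cc(C=O)cc(OC)c1O[Si](C(C)C)(C(C)C)C(C)C | intermediate
3 | rac-1-[3,5-dimethoxy-4-(triisopropylsilyloxy)phenyl]prop-2-en-1-ol | COc1cc(cc(OC)c1O[Si](C(C)C)(C(C)C)C(C)C)C(O)C=C | intermediate
4 | (R)-[3,5-dimethoxy-4-(triisopropylsilyloxy)phenyl][(2S)-oxiran-2-yl]methanol | COc1cc(cc(OC)c1O[Si](C(C)C)(C(C)C)C(C)C)[C@@H](O)[C@@H]1CO1 | intermediate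
5 | (E)-sinapyl alcohol, 4-[(E)-3-hydroxyprop-1-en-1-yl]-2,6-dimethoxyphenol | COc1cc(/C=C/CO)cc(OC)c1O | starting material
6 | (E)-3-[4-(benzyloxy)-3,5-dimethoxyphenyl]prop-2-en-1-ol | COc1cc(/C=C/CO)cc(OC)c1OCc1ccccc1 | intermediate
7 | 2-(benzyloxy)-5-[(E)-3-bromoprop-1-en-1-yl]-1,3-dimethoxybenzene | COc1cc(/C=C/CBr)cc(OC)c1OCc1ccccc1 | intermediate
8 | (2S)-2-[(R)-{[(2E)-3-(4-benzyloxy-3,5-dimethoxyphenyl)prop-2-en-1-yl]oxy}[3,5-dimethoxy-4-(triisopropylsilyloxy)phenyl]methyl]oxirane | COc1cc(cc(OC)c1O[Si](C(C)C)(C(C)C)C(C)C)[C@@H](OC/C=C/c1cc(OC)c(OCc2ccccc2)c(OC)c1)[C@@H]1CO1 | intermediate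
9 | benzylic iodide: ring B tetrahydrofuran (2-aryl 2,3-trans, 3,4-cis) carrying on C3 the CH2O–TiCp2Cl arm and on C4 the CH(I)(4-benzyloxy-3,5-dimethoxyphenyl) group, iodide carbon of either configuration | COc1cc(cc(OC)c1O[Si](C(C)C)(C(C)C)C(C)C)[C@H]1OC[C@H](C(c2cc(OC)c(OCc3ccccc3)c(OC)c2)I)[C@@H]1CO[Ti](Cl)(C2C=CC=C2)C2C=CC=C2 | intermediate
10 | (1S,3aR,4S,6aR)-1-[4-(benzyloxy)-3,5-dimethoxyphenyl]-4-[3,5-dimethoxy-4-(triisopropylsilyloxy)phenyl]tetrahydro-1H,3H-furo[3,4-c]furan | COc1cc(cc(OC)c1O[Si](C(C)C)(C(C)C)C(C)C)[C@@H]1[C@H]2CO[C@H](c3cc(OC)c(OCc4ccccc4)c(OC)c3)[C@H]2CO1 | intermediate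
11 | 4-[(1S,3aR,4S,6aR)-4-[4-(benzyloxy)-3,5-dimethoxyphenyl]tetrahydro-1H,3H-furo[3,4-c]furan-1-yl]-2,6-dimethoxyphenol (mono-O-benzyl syringaresinol) | COc1cc(cc(OC)c1O)[C@@H]1[C@H]2CO[C@H](c3cc(OC)c(OCc4ccccc4)c(OC)c3)[C@H]2CO1 | intermediate
12 | quinone methide: 11 with the phenol ring as 2,6-dimethoxycyclohexa-2,5-dienone joined by C=C to the ring B benzylic carbon | COC1=CC(=C2OC[C@H]3[C@@H]2CO[C@@H]3c2cc(OC)c(OCc3ccccc3)c(OC)c2)C=C(OC)C1=O | intermediate
13 | hemiketal: 11 with OH on the ring B benzylic carbon (either configuration) | COc1cc(cc(OC)c1O)C1(O)[C@H]2CO[C@H](c3cc(OC)c(OCc4ccccc4)c(OC)c3)[C@H]2CO1 | intermediate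
14 | (2S,3R,4R)-2-[4-(benzyloxy)-3,5-dimethoxyphenyl]-3-(hydroxymethyl)-4-(4-hydroxy-3,5-dimethoxybenzoyl)tetrahydrofuran | COc1cc(C(=O)[C@H]2CO[C@H](c3cc(OC)c(OCc4ccccc4)c(OC)c3)[C@H]2CO)cc(OC)c1O | intermediate
15 | ciwujiatone, (2S,3R,4R)-2-(4-hydroxy-3,5-dimethoxyphenyl)-3-(hydroxymethyl)-4-(4-hydroxy-3,5-dimethoxybenzoyl)tetrahydrofuran | COc1cc(C(=O)[C@H]2CO[C@H](c3cc(OC)c(O)c(OC)c3)[C@H]2CO)cc(OC)c1O | target

**Totals**

Total step count: 10. Longest linear sequence: 8 steps (steps 1–3 and 6–10).

**Steps most likely to fail**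

Step 7. The first radical may be reduced by a second equivalent of the titanium reagent before it cyclises, or the ionic closure at C2 may show poor facial selectivity. Fallback, from 8 and rejoining at 15:
- The titanocene cyclisation is run with an aqueous acid quench instead of iodine, a known route to 4-benzyl-3-(hydroxymethyl)tetrahydrofurans. This should give (2S,3R,4R)-4-[4-(benzyloxy)-3,5-dimethoxybenzyl]-2-[3,5-dimethoxy-4-(triisopropylsilyloxy)phenyl]-3-(hydroxymethyl)tetrahydrofuran F1.
- Hydrogenolysis (H2, Pd/C, EtOAc) should give the phenol (2S,3R,4R)-4-(4-hydroxy-3,5-dimethoxybenzyl)-2-[3,5-dimethoxy-4-(triisopropylsilyloxy)phenyl]-3-(hydroxymethyl)tetrahydrofuran F2.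
- DDQ (2.2 equiv) in wet dioxane should oxidise the 4-hydroxybenzyl CH2 through the quinone methide to the aryl ketone (2S,3R,4R)-2-[3,5-dimethoxy-4-(triisopropylsilyloxy)phenyl]-3-(hydroxymethyl)-4-(4-hydroxy-3,5-dimethoxybenzoyl)tetrahydrofuran F3. Any furofuran formed by internal capture of the quinone methide should be opened to the same ketone under these conditions.
- Buffered fluoride (TBAF/AcOH, THF) should then give 15.
- Here the ring made by the radical step serves as ring A; the C2-symmetric core makes this assignment equivalent to that of the main route.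

Step 6. The alkoxide may undergo Payne rearrangement, or the electron-rich allylic bromide may decompose before etherification. Fallback, from 6 and 4 and rejoining at 8:
- Alcohol 6 is converted with methyl chloroformate and pyridine into (E)-3-[4-(benzyloxy)-3,5-dimethoxyphenyl]prop-2-en-1-yl methyl carbonate F4.
- F4 is coupled with the zinc alkoxide of 4 (Et2Zn, 0.5 equiv) under catalysis by zerovalent palladium formed from Pd(OAc)2 and 2-(di-tert-butylphosphino)biphenyl in THF at rt.
- This Tsuji–Trost allylic etherification needs no alkali alkoxide and no allylic halide, and should give the linear (E)-ether 8.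

Step 9. The benzyloxy-substituted ring may be oxidised in competition, so that ring A opens as well. Fallback, from 10 and rejoining at 15, with the bystander ring made electron-poor before the oxidation:
- Hydrogenolysis of 10 (H2, Pd/C) should give 4-[(1S,3aR,4S,6aR)-4-[3,5-dimethoxy-4-(triisopropylsilyloxy)phenyl]tetrahydro-1H,3H-furo[3,4-c]furan-1-yl]-2,6-dimethoxyphenol F5.
- Acetylation (Ac2O, pyridine) should give the aryl acetate 4-[(1S,3aR,4S,6aR)-4-[3,5-dimethoxy-4-(triisopropylsilyloxy)phenyl]tetrahydro-1H,3H-furo[3,4-c]furan-1-yl]-2,6-dimethoxyphenyl acetate F6.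
- Desilylation (HF·pyridine, THF) should give 4-[(1S,3aR,4S,6aR)-4-(4-hydroxy-3,5-dimethoxyphenyl)tetrahydro-1H,3H-furo[3,4-c]furan-1-yl]-2,6-dimethoxyphenyl acetate F7.
- DDQ in wet THF should then open only the ring next to the free phenol, giving (2S,3R,4R)-2-(4-acetoxy-3,5-dimethoxyphenyl)-3-(hydroxymethyl)-4-(4-hydroxy-3,5-dimethoxybenzoyl)tetrahydrofuran F8.
- Hydrazine acetate in DMF at rt should remove the phenolic acetate under near-neutral conditions to give 15.

**Further compounds**

F1 | step 7 | (2S,3R,4R)-4-[4-(benzyloxy)-3,5-dimethoxybenzyl]-2-[3,5-dimethoxy-4-(triisopropylsilyloxy)phenyl]-3-(hydroxymethyl)tetrahydrofuran | COc1cc(cc(OC)c1O[Si](C(C)C)(C(C)C)C(C)C)[C@H]1OC[C@H](Cc2cc(OC)c(OCc3ccccc3)c(OC)c2)[C@@H]1CO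
F2 | step 7 | (2S,3R,4R)-4-(4-hydroxy-3,5-dimethoxybenzyl)-2-[3,5-dimethoxy-4-(triisopropylsilyloxy)phenyl]-3-(hydroxymethyl)tetrahydrofuran | COc1cc(cc(OC)c1O[Si](C(C)C)(C(C)C)C(C)C)[C@H]1OC[C@H](Cc2cc(OC)c(O)c(OC)c2)[C@@H]1CO
F3 | step 7 | (2S,3R,4R)-2-[3,5-dimethoxy-4-(triisopropylsilyloxy)phenyl]-3-(hydroxymethyl)-4-(4-hydroxy-3,5-dimethoxybenzoyl)tetrahydrofuran | COc1cc(cc(OC)c1O[Si](C(C)C)(C(C)C)C(C)C)[C@H]1OC[C@H](C(=O)c2cc(OC)c(O)c(OC)c2)[C@@H]1CO
F4 | step 6 | (E)-3-[4-(benzyloxy)-3,5-dimethoxyphenyl]prop-2-en-1-yl methyl carbonate | COC(=O)OC/C=C/c1cc(OC)c(OCc2ccccc2)c(OC)c1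
F5 | step 9 | 4-[(1S,3aR,4S,6aR)-4-[3,5-dimethoxy-4-(triisopropylsilyloxy)phenyl]tetrahydro-1H,3H-furo[3,4-c]furan-1-yl]-2,6-dimethoxyphenol | COc1cc(cc(OC)c1O[Si](C(C)C)(C(C)C)C(C)C)[C@@H]1[C@H]2CO[C@H](c3cc(OC)c(O)c(OC)c3)[C@H]2CO1
F6 | step 9 | 4-[(1S,3aR,4S,6aR)-4-[3,5-dimethoxy-4-(triisopropylsilyloxy)phenyl]tetrahydro-1H,3H-furo[3,4-c]furan-1-yl]-2,6-dimethoxyphenyl acetate | COc1cc(cc(OC)c1O[Si](C(C)C)(C(C)C)C(C)C)[C@@H]1[C@H]2CO[C@H](c3cc(OC)c(OC(C)=O)c(OC)c3)[C@H]2CO1
F7 | step 9 | 4-[(1S,3aR,4S,6aR)-4-(4-hydroxy-3,5-dimethoxyphenyl)tetrahydro-1H,3H-furo[3,4-c]furan-1-yl]-2,6-dimethoxyphenyl acetate | COc1cc(cc(OC)c1O)[C@@H]1[C@H]2CO[C@H](c3cc(OC)c(OC(C)=O)c(OC)c3)[C@H]2CO1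
F8 | step 9 | (2S,3R,4R)-2-(4-acetoxy-3,5-dimethoxyphenyl)-3-(hydroxymethyl)-4-(4-hydroxy-3,5-dimethoxybenzoyl)tetrahydrofuran | COc1cc(C(=O)[C@H]2CO[C@H](c3cc(OC)c(OC(C)=O)c(OC)c3)[C@H]2CO)cc(OC)c1O
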